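**Plan**

1. Ring atoms are called C1 (quaternary, CH3 and trienyl chain), C2 (CHCH3), C3, C4, C5 (carries =C(CH3)CHO) and C6 (CH with the hydroxypropyl chain). The retrosynthesis cuts, in this order, the O–Si bond, ring bond C2–C3, the C4–C5 bond (a vinyl group), the C5–C(CH3) bond, the C1–C6 bond and one ester C–O bond. This leads to geranylgeraniol (20 of the 30 carbons, all three E chain alkenes) and a 5-silyloxypentanoic acid.
2. Forward: ester formation, then an Ireland–Claisen rearrangement that makes C1–C6 and leaves a vinyl group on C1. The acid carbon (C5) is grown into a 2-methyl-3-vinyl enal through a β-keto ester and an E enol triflate. The only ring is closed in the penultimate step, followed by desilylation.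
3. Enabling feature: C2 is a CH(CH3) next to quaternary C1, so a vinyl group on C1 is a latent C2 radical (H• to its CH2 terminus writes the methyl group). The exocyclic tetrasubstituted C5=C(CH3)CHO alkene, extended by a vinyl group, makes C3 a δ-acceptor, and its allylic 1,3-strain holds the C6 side chain axial in the closing chair.
4. Stereochemistry: C1 and C6 come from the chair Claisen transition state (relative) under a chiral diazaborolidine controller (absolute). The enal geometry comes from the E enol triflate and a retentive coupling. C2 comes from the cyclisation.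

Key step: step 8

Assumption: the (4S,5S) boron controller is taken to give the (2S,3R) acid 6; if its facial sense proves opposite, the (4R,5R) reagent is used and nothing else changes.

**Step 1**
Reactants: 1 (2E,6E,10E)-geranylgeraniol; 2 5-(tert-butyldimethylsilyloxy)pentanoic acid
Product: 3 (2E,6E,10E)-geranylgeranyl 5-(tert-butyldimethylsilyloxy)pentanoate
Conditions: DCC, DMAP (cat.), CH2Cl2, 0 °C to 22 °C
Reagents that add atoms: none
Why: Steglich esterification of a primary allylic alcohol is mild enough to leave the three E trisubstituted alkenes and the silyl ether untouched.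

**Step 2**
Reactants: 3 (2E,6E,10E)-geranylgeranyl 5-(tert-butyldimethylsilyloxy)pentanoate
Product: 6 (2S,3R,6E,10E)-2-[3-(tert-butyldimethylsilyloxy)propyl]-3-ethenyl-3,7,11,15-tetramethylhexadeca-6,10,14-trienoic acid, via boron ketene acetal 4 (not isolated), via acyloxyborane 5 (not isolated)
Conditions: (4S,5S)-2-bromo-1,3-bis{[3,5-bis(trifluoromethyl)phenyl]sulfonyl}-4,5-diphenyl-1,3,2-diazaborolidine (1.2 equiv, preformed), i-Pr2NEt, CH2Cl2, −78 °C, then −20 °C to 4 °C; aqueous work-up
Reagents that add atoms: none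
Why: Enantioselective Ireland–Claisen rearrangement of the Z(O) boron enolate through a chair transition state, in which the E allyl terminus places its CH3 axial and the chain equatorial and the enolate substituent is equatorial, should create the quaternary carbon and its neighbour together with the required relative configuration, the face being chosen by the diazaborolidine.

**Step 3**
Reactants: 6 (2S,3R,6E,10E)-2-[3-(tert-butyldimethylsilyloxy)propyl]-3-ethenyl-3,7,11,15-tetramethylhexadeca-6,10,14-trienoic acid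
Product: 8 ethyl (4S,5R,8E,12E)-4-[3-(tert-butyldimethylsilyloxy)propyl]-5-ethenyl-2,5,9,13,17-pentamethyl-3-oxooctadeca-8,12,16-trienoate (both C2 epimers), via acyl imidazolide 7 (not isolated)
Conditions: CDI, THF, 22 °C; then lithium enolate of ethyl propionate (from LiN(i-Pr)2 and ethyl propionate, 3.3 equiv), THF, −78 °C to −20 °C; AcOH quench
Reagents that add atoms: ethyl propionate, CCC(=O)OCC
Why: Crossed Claisen condensation (C-acylation of an ester enolate by an acyl imidazolide) should give the β-keto ester, which is stored in the flask as its doubly stabilised enolate and so protects the stereocentre next to the ketone.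

**Step 4**
Reactants: 8 ethyl (4S,5R,8E,12E)-4-[3-(tert-butyldimethylsilyloxy)propyl]-5-ethenyl-2,5,9,13,17-pentamethyl-3-oxooctadeca-8,12,16-trienoate
Product: 9 ethyl (2E,4S,5R,8E,12E)-4-[3-(tert-butyldimethylsilyloxy)propyl]-5-ethenyl-2,5,9,13,17-pentamethyl-3-(trifluoromethylsulfonyloxy)octadeca-2,8,12,16-tetraenoate
Conditions: Tf2O, aq. Me4NOH, toluene, 0 °C
Reagents that add atoms: trifluoromethanesulfonic anhydride, O=S(=O)(OS(=O)(=O)C(F)(F)F)C(F)(F)F
Why: O-sulfonylation of the non-chelated tetraalkylammonium enolate of a β-keto ester should give the E enol triflate (triflate trans to the ester), which places the ester on the side of the branched carbon as the enal requires.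

**Step 5**
Reactants: 9 ethyl (2E,4S,5R,8E,12E)-4-[3-(tert-butyldimethylsilyloxy)propyl]-5-ethenyl-2,5,9,13,17-pentamethyl-3-(trifluoromethylsulfonyloxy)octadeca-2,8,12,16-tetraenoate
Product: 10 ethyl (2Z,4S,5R,8E,12E)-4-[3-(tert-butyldimethylsilyloxy)propyl]-3,5-diethenyl-2,5,9,13,17-pentamethyloctadeca-2,8,12,16-tetraenoate
Conditions: Bu3SnCH=CH2, Pd(PPh3)4 (cat.), CuI (cat.), LiCl, DMF, 50 °C
Reagents that add atoms: tributyl(vinyl)stannane, C=C[Sn](CCCC)(CCCC)CCCC
Why: Stille coupling of an enol triflate proceeds with retention of alkene geometry, so the new vinyl group should end up cis to the methyl group.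

**Step 6**
Reactants: 10 ethyl (2Z,4S,5R,8E,12E)-4-[3-(tert-butyldimethylsilyloxy)propyl]-3,5-diethenyl-2,5,9,13,17-pentamethyloctadeca-2,8,12,16-tetraenoate
Product: 11 (2Z,4S,5R,8E,12E)-4-[3-(tert-butyldimethylsilyloxy)propyl]-3,5-diethenyl-2,5,9,13,17-pentamethyloctadeca-2,8,12,16-tetraen-1-ol
Conditions: i-Bu2AlH (2.5 equiv), CH2Cl2, −78 °C to −40 °C; aq. potassium sodium tartrate
Reagents that add atoms: none
Why: 1,2-Reduction of a hindered conjugated ester by i-Bu2AlH should give the allylic alcohol without touching the alkenes or the silyl ether.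

**Step 7**
Reactants: 11 (2Z,4S,5R,8E,12E)-4-[3-(tert-butyldimethylsilyloxy)propyl]-3,5-diethenyl-2,5,9,13,17-pentamethyloctadeca-2,8,12,16-tetraen-1-ol
Product: 12 (2Z,4S,5R,8E,12E)-4-[3-(tert-butyldimethylsilyloxy)propyl]-3,5-diethenyl-2,5,9,13,17-pentamethyloctadeca-2,8,12,16-tetraenal
Conditions: MnO2 (excess), CH2Cl2, 22 °C, dark
Reagents that add atoms: none
Why: Allylic oxidation with MnO2 is neutral and should deliver the dienal without isomerising the tetrasubstituted alkene or the stereocentre in its γ-position.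

**Step 8**
Reactants: 12 (2Z,4S,5R,8E,12E)-4-[3-(tert-butyldimethylsilyloxy)propyl]-3,5-diethenyl-2,5,9,13,17-pentamethyloctadeca-2,8,12,16-tetraenal
Product: 14 (2Z)-2-[(2S,3R,4R)-2-[3-(tert-butyldimethylsilyloxy)propyl]-3,4-dimethyl-3-[(3E,7E)-4,8,12-trimethyltrideca-3,7,11-trien-1-yl]cyclohexylidene]propanal, via dienol 13 (not isolated)
Conditions: CoCl[N,N′-bis(3,5-di-tert-butylsalicylidene)-1,2-cyclohexanediaminate] (10 mol%, trivalent cobalt), PhSiH3 (1.5 equiv), EtOH (3 equiv), benzene (high dilution), 22 °C, argon, dark; then PPTS (cat.), CH2Cl2, 0 °C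
Reagents that add atoms: none
Why: Proposed new method: a bulky cobalt hydride of the salen type (trivalent cobalt, regenerated by PhSiH3) should transfer a hydrogen atom only to the unhindered, electron-neutral CH2 terminus of the vinyl group on the quaternary carbon (the trisubstituted chain alkenes are too hindered and the dienal too electron-poor), and the secondary radical formed at C2 then adds to C3, the δ-carbon of the 2-methyl-3-vinyl enal, after which divalent cobalt captures the dienyl-oxy radical and EtOH releases dienol 13, whose γ-protonation at C4 gives the conjugated enal. The closest known reactions are the Fe(acac)3/PhSiH3 reductive alkene–enone (Giese) cyclisation and the terminal-alkene-selective MHAT cycloisomerisation with cobalt salen complexes, the new elements being the vinylogous (1,6) acceptor and reductive turnover on cobalt. The cyclohexane closes 6-endo-trig, because attack at C3 gives a delocalised radical whereas 5-exo attack at C4 would give an unstabilised primary one, and the competing 5-exo addition to the first chain alkene is an unactivated and slower process. The new stereocentre at C2 is set in a chair-like transition state in which allylic 1,3-strain with the formyl group keeps the C6–H bond in the plane of the tetrasubstituted alkene and the C6 side chain axial, so that the methyl group on the radical carbon goes equatorial, trans to the C1 methyl group. The alkene geometry is expected to persist because the s-trans dienol is protonated at C4 from the conformer that keeps the small formyl group beside the crowded C6, which should also be the thermodynamically preferred isomer.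

**Step 9**
Reactants: 14 (2Z)-2-[(2S,3R,4R)-2-[3-(tert-butyldimethylsilyloxy)propyl]-3,4-dimethyl-3-[(3E,7E)-4,8,12-trimethyltrideca-3,7,11-trien-1-yl]cyclohexylidene]propanal
Product: 15 (2Z)-2-[(2S,3R,4R)-2-(3-hydroxypropyl)-3,4-dimethyl-3-[(3E,7E)-4,8,12-trimethyltrideca-3,7,11-trien-1-yl]cyclohexylidene]propanal
Conditions: HF·pyridine, pyridine, THF, 0 °C
Reagents that add atoms: none
Why: Buffered fluoride desilylation of a primary silyl ether avoids the base that could deprotonate the γ-position of the enal.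

**Compound list**

1 | (2E,6E,10E)-geranylgeraniol | CC(C)=CCC/C(C)=C/CC/C(C)=C/CC/C(C)=C/CO | starting material
2 | 5-(tert-butyldimethylsilyloxy)pentanoic acid | O=C(O)CCCCO[Si](C)(C)C(C)(C)C | starting material
3 | (2E,6E,10E)-geranylgeranyl 5-(tert-butyldimethylsilyloxy)pentanoate | CC(C)=CCC/C(C)=C/CC/C(C)=C/CC/C(C)=C/COC(=O)CCCCO[Si](C)(C)C(C)(C)C | intermediate
4 | Z(O) boron ketene acetal of 3 carrying the (4S,5S)-1,3-bis(arylsulfonyl)-4,5-diphenyl-1,3,2-diazaborolidin-2-yl group on oxygen (not isolated) | CC(C)=CCC/C(C)=C/CC/C(C)=C/CC/C(C)=C/CO/C(OB1N(S(=O)(=O)c2cc(C(F)(F)F)cc(C(F)(F)F)c2)[C@@H](c2ccccc2)[C@H](c2ccccc2)N1S(=O)(=O)c1cc(C(F)(F)F)cc(C(F)(F)F)c1)=C/CCCO[Si](C)(C)C(C)(C)C | intermediate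
5 | acyloxyborane of acid 6 with the same diazaborolidinyl group (not isolated) | CC(C)=CCC/C(C)=C/CC/C(C)=C/CC[C@](C)(C=C)[C@H](CCCO[Si](C)(C)C(C)(C)C)C(=O)OB1N(S(=O)(=O)c2cc(C(F)(F)F)cc(C(F)(F)F)c2)[C@@H](c2ccccc2)[C@H](c2ccccc2)N1S(=O)(=O)c1cc(C(F)(F)F)cc(C(F)(F)F)c1 | intermediate
6 | (2S,3R,6E,10E)-2-[3-(tert-butyldimethylsilyloxy)propyl]-3-ethenyl-3,7,11,15-tetramethylhexadeca-6,10,14-trienoic acid | CC(C)=CCC/C(C)=C/CC/C(C)=C/CC[C@](C)(C=C)[C@H](CCCO[Si](C)(C)C(C)(C)C)C(=O)O | intermediate
7 | N-acyl imidazole of acid 6 (not isolated) | CC(C)=CCC/C(C)=C/CC/C(C)=C/CC[C@](C)(C=C)[C@H](CCCO[Si](C)(C)C(C)(C)C)C(=O)n1ccnc1 | intermediate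
8 | ethyl (4S,5R,8E,12E)-4-[3-(tert-butyldimethylsilyloxy)propyl]-5-ethenyl-2,5,9,13,17-pentamethyl-3-oxooctadeca-8,12,16-trienoate, both C2 epimers | CC(C)=CCC/C(C)=C/CC/C(C)=C/CC[C@](C)(C=C)[C@H](CCCO[Si](C)(C)C(C)(C)C)C(=O)C(C)C(=O)OCC | intermediate
9 | ethyl (2E,4S,5R,8E,12E)-4-[3-(tert-butyldimethylsilyloxy)propyl]-5-ethenyl-2,5,9,13,17-pentamethyl-3-(trifluoromethylsulfonyloxy)octadeca-2,8,12,16-tetraenoate | CC(C)=CCC/C(C)=C/CC/C(C)=C/CC[C@](C)(C=C)[C@H](CCCO[Si](C)(C)C(C)(C)C)/C(OS(=O)(=O)C(F)(F)F)=C(/C)C(=O)OCC | intermediate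
10 | ethyl (2Z,4S,5R,8E,12E)-4-[3-(tert-butyldimethylsilyloxy)propyl]-3,5-diethenyl-2,5,9,13,17-pentamethyloctadeca-2,8,12,16-tetraenoate | CC(C)=CCC/C(C)=C/CC/C(C)=C/CC[C@](C)(C=C)[C@H](CCCO[Si](C)(C)C(C)(C)C)/C(C=C)=C(/C)C(=O)OCC | intermediate
11 | (2Z,4S,5R,8E,12E)-4-[3-(tert-butyldimethylsilyloxy)propyl]-3,5-diethenyl-2,5,9,13,17-pentamethyloctadeca-2,8,12,16-tetraen-1-ol | CC(C)=CCC/C(C)=C/CC/C(C)=C/CC[C@](C)(C=C)[C@H](CCCO[Si](C)(C)C(C)(C)C)/C(C=C)=C(/C)CO | intermediate
12 | (2Z,4S,5R,8E,12E)-4-[3-(tert-butyldimethylsilyloxy)propyl]-3,5-diethenyl-2,5,9,13,17-pentamethyloctadeca-2,8,12,16-tetraenal | CC(C)=CCC/C(C)=C/CC/C(C)=C/CC[C@](C)(C=C)[C@H](CCCO[Si](C)(C)C(C)(C)C)/C(C=C)=C(/C)C=O | intermediate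
13 | cyclised dienol: cyclohexene with the ring alkene between C4 and C5 and a 1-hydroxyprop-1-en-2-yl group on C5, OH cis to the methyl group (not isolated) | CC(C)=CCC/C(C)=C/CC/C(C)=C/CC[C@]1(C)[C@H](C)CC=C(/C(C)=C/O)[C@H]1CCCO[Si](C)(C)C(C)(C)C | intermediate
14 | (2Z)-2-[(2S,3R,4R)-2-[3-(tert-butyldimethylsilyloxy)propyl]-3,4-dimethyl-3-[(3E,7E)-4,8,12-trimethyltrideca-3,7,11-trien-1-yl]cyclohexylidene]propanal | CC(C)=CCC/C(C)=C/CC/C(C)=C/CC[C@]1(C)[C@H](C)CC/C(=C(\C)C=O)[C@H]1CCCO[Si](C)(C)C(C)(C)C | intermediate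
15 | (2Z)-2-[(2S,3R,4R)-2-(3-hydroxypropyl)-3,4-dimethyl-3-[(3E,7E)-4,8,12-trimethyltrideca-3,7,11-trien-1-yl]cyclohexylidene]propanal | CC(C)=CCC/C(C)=C/CC/C(C)=C/CC[C@]1(C)[C@H](C)CC/C(=C(\C)C=O)[C@H]1CCCO | target

**Totals and risks**

Total step count: 9. Longest linear sequence: 9 steps (1 and 2 to 15).

Steps most likely to fail:

1. Step 8 (proposed new method). Hydrogen-atom transfer may go to a chain alkene or to the dienal instead of the vinyl group, and the alkene position or geometry may be scrambled when the dienol ketonises. The fallback uses known chemistry, sets out from 10 and comes back at 14. Tsuji–Wacker oxidation (PdCl2 cat., CuCl, O2, DMF/H2O) of the isolated terminal vinyl group should give the methyl ketone F1. NaBH4/CeCl3 reduction should give the secondary alcohol F2, and PhOC(S)Cl/pyridine the phenyl thionocarbonate F3. Slow addition of Bu3SnH/AIBN (benzene, 80 °C) should generate the same C2 radical by Barton–McCombie fragmentation; 6-endo cyclisation then gives the cyclised ethyl ester F4. Reduction with i-Bu2AlH should give the allylic alcohol F5, and MnO2 oxidises it to 14.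

2. Step 2. The chair/boat preference or the enolate geometry may be insufficient (poor diastereoselectivity), the facial selectivity may be eroded, or the Lewis acidic boron reagent may cleave the silyl ether. The fallback sets out from 3 and comes back at 6. LiN(i-Pr)2 in THF/DMPU with Me3SiCl at −78 °C should give the Z(O) silyl ketene acetal F6, which rearranges on warming to the racemic trimethylsilyl ester F7. Hydrolysis on work-up gives the racemic acid, that is 6 together with its enantiomer F8, and the two are separated by preparative chromatography on a chiral stationary phase.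

3. Step 4. O-sulfonylation of the hindered, fully substituted enolate may give incomplete E selectivity. The fallback sets out from 6 and comes back at 10. LiAlH4 reduction should give the primary alcohol F9, and Dess–Martin oxidation the aldehyde F10. The Ohira–Bestmann reagent with K2CO3 in MeOH should give the terminal alkyne F11, and n-BuLi then ClCO2Et the ynoate F12. Syn addition of (CH2=CH)2CuLi at −78 °C with iodine trapping should give the iodo dienoate F13 (vinyl cis to iodine). Stille methylation with retention (Me4Sn, Pd(PPh3)4, CuI, DMF) then gives 10.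

**Further compounds**

F1 | step 8 | methyl ketone: 10 with acetyl in place of the ethenyl group on the quaternary carbon | CC(C)=CCC/C(C)=C/CC/C(C)=C/CC[C@](C)(C(C)=O)[C@H](CCCO[Si](C)(C)C(C)(C)C)/C(C=C)=C(/C)C(=O)OCC
F2 | step 8 | secondary alcohol from F1, both carbinol epimers | CC(C)=CCC/C(C)=C/CC/C(C)=C/CC[C@](C)(C(C)O)[C@H](CCCO[Si](C)(C)C(C)(C)C)/C(C=C)=C(/C)C(=O)OCC
F3 | step 8 | O-phenyl thionocarbonate of F2 | CC(C)=CCC/C(C)=C/CC/C(C)=C/CC[C@](C)(C(C)OC(=S)Oc1ccccc1)[C@H](CCCO[Si](C)(C)C(C)(C)C)/C(C=C)=C(/C)C(=O)OCC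
F4 | step 8 | cyclised ethyl ester: 14 with CO2Et in place of CHO | CC(C)=CCC/C(C)=C/CC/C(C)=C/CC[C@]1(C)[C@H](C)CC/C(=C(\C)C(=O)OCC)[C@H]1CCCO[Si](C)(C)C(C)(C)C
F5 | step 8 | allylic alcohol: 14 with CH2OH in place of CHO | CC(C)=CCC/C(C)=C/CC/C(C)=C/CC[C@]1(C)[C@H](C)CC/C(=C(\C)CO)[C@H]1CCCO[Si](C)(C)C(C)(C)C
F6 | step 2 | Z(O) trimethylsilyl ketene acetal of 3 | CC(C)=CCC/C(C)=C/CC/C(C)=C/CC/C(C)=C/CO/C(O[Si](C)(C)C)=C/CCCO[Si](C)(C)C(C)(C)C
F7 | step 2 | trimethylsilyl ester of the rearranged acid, racemic (one enantiomer drawn) | CC(C)=CCC/C(C)=C/CC/C(C)=C/CC[C@](C)(C=C)[C@H](CCCO[Si](C)(C)C(C)(C)C)C(=O)O[Si](C)(C)C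
F8 | step 2 | (2R,3S) enantiomer of acid 6 | CC(C)=CCC/C(C)=C/CC/C(C)=C/CC[C@@](C)(C=C)[C@@H](CCCO[Si](C)(C)C(C)(C)C)C(=O)O
F9 | step 4 | primary alcohol from reduction of acid 6 | CC(C)=CCC/C(C)=C/CC/C(C)=C/CC[C@](C)(C=C)[C@H](CCCO[Si](C)(C)C(C)(C)C)CO
F10 | step 4 | aldehyde corresponding to acid 6 | CC(C)=CCC/C(C)=C/CC/C(C)=C/CC[C@](C)(C=C)[C@H](CCCO[Si](C)(C)C(C)(C)C)C=O
F11 | step 4 | terminal alkyne from F10 | CC(C)=CCC/C(C)=C/CC/C(C)=C/CC[C@](C)(C=C)[C@H](CCCO[Si](C)(C)C(C)(C)C)C#C
F12 | step 4 | ethyl ynoate from F11 | CC(C)=CCC/C(C)=C/CC/C(C)=C/CC[C@](C)(C=C)[C@H](CCCO[Si](C)(C)C(C)(C)C)C#CC(=O)OCC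
F13 | step 4 | ethyl 2-iodo dienoate: 10 with iodine in place of the 2-methyl group, vinyl cis to iodine | CC(C)=CCC/C(C)=C/CC/C(C)=C/CC[C@](C)(C=C)[C@H](CCCO[Si](C)(C)C(C)(C)C)/C(C=C)=C(/I)C(=O)OCC
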